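**Plan**

1. Numbering: chroman O1 to C8a; side chain C1' (on C2) through the C3'=C4' alkene, the methyl-bearing C8' and the C9' ketone to C12'.
2. Retrosynthesis first cuts C9'–C10' (prenyl nucleophile plus an (8'S)-aldehyde) and traces C8'–H and C9'–O back to the terminal isopropylidene group of a farnesol-derived chain.
3. The benzene ring is a para-alkoxyphenol (O1 on C8a para to the OH on C6, methyl on C8, C4 on C4a), the pattern an alkenyl(alkoxy)carbene of Cr(CO)5, one CO and an alkyne assemble. Cutting C4a–C8a, C5–C6 and C6–C7 therefore leaves an isopropenyl carbene whose oxygen carries C2 with a but-3-ynyl arm.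
4. Forward: farnesol is taken to the (R)-tertiary alkynol (steps 1–5) and loaded onto the chromium carbene (steps 6–7). One thermolysis closes the dihydropyran and benzene rings together (step 8). The chain is finished by allylic oxidation, hydrogenation, prenylation and oxidation (steps 9–15).
5. Stereochemistry: C2 comes from the Sharpless epoxidation of step 1 and its C–O bond is never broken; C8' comes from the Ru(OAc)2[(S)-BINAP] hydrogenation of step 11.

Key step: step 8

Remark: the target SMILES is read as the (2R,8'S) isomer; the ligand antipode in step 11 is assigned by analogy with geraniol and is an assumption of the proposal.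

**Route**

Step 1
Reactants: 1 (2E,6E)-farnesol
Product: 2 (2R,3R)-2,3-epoxyfarnesol
Conditions: Ti(OiPr)4 (cat.), D-(−)-diethyl tartrate (cat.), t-BuOOH, 4 Å molecular sieves, CH2Cl2, −20 °C
Reagents that add atoms: tert-butyl hydroperoxide, CC(C)(C)OO
Why: Sharpless asymmetric epoxidation; the titanium tartrate binds the allylic hydroxyl, so only C2=C3 of farnesol is epoxidised, and the D-tartrate should deliver oxygen to the face that gives the (2R,3R)-epoxide, which fixes the future chroman C2.

Step 2
Reactants: 2 (2R,3R)-2,3-epoxyfarnesol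
Product: 3 (3R,6E)-3,7,11-trimethyldodeca-6,10-diene-1,3-diol
Conditions: NaAlH2(OCH2CH2OMe)2, THF, 0 °C
Reagents that add atoms: none
Why: Hydroxyl-directed reductive epoxide opening; the alkoxyaluminium hydride delivers hydride to the secondary epoxide carbon, giving the 1,3-diol with the tertiary C–O bond and its configuration untouched.

Step 3
Reactants: 3 (3R,6E)-3,7,11-trimethyldodeca-6,10-diene-1,3-diol
Product: 4 (3R,6E)-3-hydroxy-3,7,11-trimethyldodeca-6,10-dien-1-yl 4-methylbenzenesulfonate
Conditions: TsCl, Et3N, DMAP (cat.), CH2Cl2, 0 °C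
Reagents that add atoms: 4-toluenesulfonyl chloride, Cc1ccc(cc1)S(Cl)(=O)=O
Why: Selective sulfonylation; the primary hydroxyl reacts far faster than the tertiary one.

Step 4
Reactants: 4 primary tosylate
Product: 5 (3R,6E)-3,7,11-trimethyl-3-(triethylsilyloxy)dodeca-6,10-dien-1-yl 4-methylbenzenesulfonate
Conditions: Et3SiOTf, 2,6-lutidine, CH2Cl2, −78 to 0 °C
Reagents that add atoms: triethylsilyl trifluoromethanesulfonate, CC[Si](CC)(CC)OS(=O)(=O)C(F)(F)F
Why: Silyl triflate silylation of a tertiary alcohol; masking it keeps the alkoxide from closing an oxetane onto the tosylate, or fragmenting, under the strongly basic conditions of the next step.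

Step 5
Reactants: 5 silylated tosylate
Product: 7 (5R,8E)-5,9,13-trimethyltetradeca-8,12-dien-1-yn-5-ol, via alkynyl triethylsilyl ether 6 (not isolated)
Conditions: LiC≡CH·H2NCH2CH2NH2, DMSO, rt; then Bu4NF, THF, 40 °C
Reagents that add atoms: lithium acetylide–ethylenediamine complex, [Li]C#C.NCCN
Why: SN2 alkylation of lithium acetylide by a primary tosylate adds the two carbons that become C4a and C5; fluoride then frees the tertiary hydroxyl without touching its C–O bond.

Step 6
Reactants: 8 2-bromopropene; 9 chromium hexacarbonyl, Cr(CO)6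
Product: 12 tetramethylammonium pentacarbonyl(2-methylpropenoyl)chromate, via isopropenyllithium 10 (not isolated), via lithium acylchromate 11 (not isolated)
Conditions: t-BuLi (2 equiv), Et2O, −78 °C; Cr(CO)6, Et2O, −78 °C to rt; then Me4NBr, H2O
Reagents that add atoms: tetramethylammonium bromide, C[N+](C)(C)C.[Br-]
Why: Fischer acylmetalate synthesis; bromine–lithium exchange gives isopropenyllithium, which adds to a CO ligand, and cation exchange gives a storable salt whose oxygen is the nucleophilic site.

Step 7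
Reactants: 12 tetramethylammonium acylchromate (excess); 7 tertiary alkynol
Product: 15 pentacarbonyl{2-methyl-1-[(5R,8E)-5,9,13-trimethyltetradeca-8,12-dien-1-yn-5-yloxy]prop-2-en-1-ylidene}chromium, via sodium alkoxide 13 (not isolated), via pivaloyloxycarbene complex 14 (not isolated)
Conditions: 7, NaH (1.0 equiv), THF, 0 °C to rt; separately 12, t-BuCOCl (slightly less than 1 equiv), CH2Cl2, −40 °C; alkoxide solution added at −78 °C, then to −20 °C; rapid silica filtration under Ar
Reagents that add atoms: none
Why: Proposed new method: O-acylation of the acylchromate gives a pivaloyloxycarbene, a mixed-anhydride analogue whose carbene carbon is its most electrophilic site, so the tertiary alkoxide should add there and the tetrahedral adduct should expel pivalate (the carbinol C–O bond is not involved, hence retention at the future C2), while the tert-butyl group shields the ester carbonyl from acyl transfer and the low temperature disfavours conjugate addition to the isopropenyl group; the closest known reaction type is the alcoholysis of acetoxy- or pivaloyloxycarbene chromium complexes generated in the flask by primary and secondary alcohols, ω-alkynols and menthol included.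

Step 8
Reactants: 15 isopropenyl(alkynyloxy)carbene complex
Product: 17 (2R)-2-[(3E)-4,8-dimethylnona-3,7-dien-1-yl]-2,8-dimethylchroman-6-ol, via tricarbonylchromium arene complex 16 (not isolated)
Conditions: THF (0.005 M), 55 °C, Ar; then air, Et2O, daylight, rt
Reagents that add atoms: none
Why: Loss of one CO from 15 opens a site for the tethered alkyne, which inserts into the Cr=C bond with its internal carbon on the carbene carbon (C4a–C8a); a CO ligand then inserts to give a chromium-bound dienylketene (C5–C6), and 6π-electrocyclisation onto the isopropenyl CH2 (C6–C7) followed by tautomerisation gives the C6 phenol as its Cr(CO)3 complex 16, which air demetallates. The closest known reaction type is the intramolecular Dötz benzannulation of carbene complexes that carry the alkyne on the alkoxy oxygen; the tertiary carbinol is new only as a substituent, and its geminal substitution should favour the folded conformer. The dihydropyran ring closes in the insertion event as a six-membered closure that is exo with respect to the alkyne, through the O1–C2–C3–C4 tether; the benzene ring closes by the electrocyclisation of the dienylketene. No stereocentre is formed, and C2, none of whose bonds is touched, keeps the configuration set in step 1. The step needs the reversed alkyne regiochemistry (C4a on C8a, C5–H next to C6–OH), which the three-carbon tether enforces because the normal orientation cannot span the ring; it also needs intramolecular over intermolecular insertion, secured by high dilution, and alkyne over alkene capture, secured because a terminal alkyne inserts well below the temperature at which an alkoxycarbene of Cr(CO)5 cyclopropanates an unactivated trisubstituted alkene.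

Step 9
Reactants: 17 chromanol
Product: 18 tert-butyl{[(2R)-2-[(3E)-4,8-dimethylnona-3,7-dien-1-yl]-2,8-dimethylchroman-6-yl]oxy}dimethylsilane
Conditions: t-BuMe2SiCl, imidazole, DMF, rt
Reagents that add atoms: tert-butyldimethylsilyl chloride, CC(C)(C)[Si](C)(C)Cl
Why: Standard phenol silylation; the silyl ether shields the easily oxidised para-alkoxyphenol from the oxidants that follow.

Step 10
Reactants: 18 silyl ether
Product: 20 (2E,6E)-9-[(2R)-6-(tert-butyldimethylsilyloxy)-2,8-dimethylchroman-2-yl]-2,6-dimethylnona-2,6-dien-1-ol, via (2E,6E)-enal 19 (not isolated)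
Conditions: SeO2 (cat.), t-BuOOH, salicylic acid (cat.), CH2Cl2, 0 °C to rt; then NaBH4, MeOH, 0 °C
Reagents that add atoms: selenium dioxide, O=[Se]=O (oxygen carrier); tert-butyl hydroperoxide, CC(C)(C)OO (reoxidant that supplies the oxygen)
Why: Selenium dioxide allylic oxidation (ene reaction, then [2,3]-sigmatropic shift) attacks the (E)-methyl of the terminal, most accessible trisubstituted alkene and gives the (E)-allylic alcohol at C9'; the part over-oxidised to enal 19 is returned by borohydride.

Step 11
Reactants: 20 (E)-allylic alcohol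
Product: 21 (2S,6E)-9-[(2R)-6-(tert-butyldimethylsilyloxy)-2,8-dimethylchroman-2-yl]-2,6-dimethylnon-6-en-1-ol
Conditions: Ru(OAc)2[(S)-BINAP] (cat.), H2 (100 atm), MeOH, rt
Reagents that add atoms: none
Why: Noyori asymmetric hydrogenation of an allylic alcohol; the hydroxyl chelates ruthenium, so only C7'=C8' is reduced while the undirected C3'=C4' alkene should remain, and the (S)-ligand should deliver hydrogen to the face that gives 8'S (face assigned from the geraniol model).

Step 12
Reactants: 21 saturated primary alcohol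
Product: 22 (2S,6E)-9-[(2R)-6-(tert-butyldimethylsilyloxy)-2,8-dimethylchroman-2-yl]-2,6-dimethylnon-6-enal
Conditions: Dess–Martin periodinane, NaHCO3, CH2Cl2, 0 °C; used at once
Reagents that add atoms: none
Why: Dess–Martin oxidation under buffered, non-enolising conditions should give the α-methyl aldehyde without epimerising C8'.

Step 13
Reactants: 22 α-methyl aldehyde; 23 1-chloro-3-methylbut-2-ene
Product: 25 (6S,10E)-13-[(2R)-6-(tert-butyldimethylsilyloxy)-2,8-dimethylchroman-2-yl]-2,6,10-trimethyltrideca-2,10-dien-5-ol (C5 epimers), via prenylbarium chloride 24 (not isolated)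
Conditions: Li, biphenyl, BaI2, THF, rt; 23, −78 °C; then 22, THF, −78 °C
Reagents that add atoms: none
Why: Allylbarium addition; prenylbarium chloride adds to aldehydes through its unsubstituted carbon, giving the linear prenyl carbinol and not the 1,1-dimethylallyl isomer, and at −78 °C addition should outrun enolisation of the aldehyde; the C9' carbinol epimers converge in step 14.

Step 14
Reactants: 25 secondary alcohol
Product: 26 (6S,10E)-13-[(2R)-6-(tert-butyldimethylsilyloxy)-2,8-dimethylchroman-2-yl]-2,6,10-trimethyltrideca-2,10-dien-5-one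
Conditions: Dess–Martin periodinane, NaHCO3, CH2Cl2, 0 °C
Reagents that add atoms: none
Why: Dess–Martin oxidation; neutral conditions should turn both carbinol epimers into one β,γ-unsaturated ketone without moving the C11'=C12' alkene into conjugation or enolising C8'.

Step 15
Reactants: 26 silyl-protected ketone
Product: 27 (6S,10E)-13-[(2R)-6-hydroxy-2,8-dimethylchroman-2-yl]-2,6,10-trimethyltrideca-2,10-dien-5-one (CNP0280076.1)
Conditions: Bu4NF, AcOH (1:1), THF, 0 °C
Reagents that add atoms: none
Why: Fluoride cleavage of an aryl silyl ether; the acetic acid buffer keeps the medium from enolising the ketone, so C8' and the β,γ-alkene should survive.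

**Compound list**

1 | (2E,6E)-farnesol | CC(C)=CCC/C(C)=C/CC/C(C)=C/CO | starting material
2 | (2R,3R)-2,3-epoxyfarnesol, [(2R,3R)-3-[(3E)-4,8-dimethylnona-3,7-dien-1-yl]-3-methyloxiran-2-yl]methanol | CC(C)=CCC/C(C)=C/CC[C@@]1(C)O[C@@H]1CO | intermediate
3 | (3R,6E)-3,7,11-trimethyldodeca-6,10-diene-1,3-diol | CC(C)=CCC/C(C)=C/CC[C@@](C)(O)CCO | intermediate
4 | (3R,6E)-3-hydroxy-3,7,11-trimethyldodeca-6,10-dien-1-yl 4-methylbenzenesulfonate | CC(C)=CCC/C(C)=C/CC[C@@](C)(O)CCOS(=O)(=O)c1ccc(C)cc1 | intermediate
5 | (3R,6E)-3,7,11-trimethyl-3-(triethylsilyloxy)dodeca-6,10-dien-1-yl 4-methylbenzenesulfonate | CC(C)=CCC/C(C)=C/CC[C@@](C)(O[Si](CC)(CC)CC)CCOS(=O)(=O)c1ccc(C)cc1 | intermediate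
6 | triethyl{[(5R,8E)-5,9,13-trimethyltetradeca-8,12-dien-1-yn-5-yl]oxy}silane | CC(C)=CCC/C(C)=C/CC[C@@](C)(O[Si](CC)(CC)CC)CCC#C | intermediate (not isolated)
7 | (5R,8E)-5,9,13-trimethyltetradeca-8,12-dien-1-yn-5-ol | CC(C)=CCC/C(C)=C/CC[C@@](C)(O)CCC#C | intermediate
8 | 2-bromopropene | C=C(C)Br | starting material
9 | chromium hexacarbonyl | O=C=[Cr](=C=O)(=C=O)(=C=O)(=C=O)=C=O | starting material
10 | isopropenyllithium | [Li]C(C)=C | intermediate (not isolated)
11 | lithium pentacarbonyl(2-methylpropenoyl)chromate | C=C(C)C([O-])=[Cr](=C=O)(=C=O)(=C=O)(=C=O)=C=O.[Li+] | intermediate (not isolated)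
12 | tetramethylammonium pentacarbonyl(2-methylpropenoyl)chromate | C=C(C)C([O-])=[Cr](=C=O)(=C=O)(=C=O)(=C=O)=C=O.C[N+](C)(C)C | intermediate
13 | sodium (5R,8E)-5,9,13-trimethyltetradeca-8,12-dien-1-yn-5-olate | CC(C)=CCC/C(C)=C/CC[C@@](C)([O-])CCC#C.[Na+] | intermediate (not isolated)
14 | pentacarbonyl[2-methyl-1-(pivaloyloxy)prop-2-en-1-ylidene]chromium | C=C(C)C(OC(=O)C(C)(C)C)=[Cr](=C=O)(=C=O)(=C=O)(=C=O)=C=O | intermediate (not isolated)
15 | pentacarbonyl{2-methyl-1-[(5R,8E)-5,9,13-trimethyltetradeca-8,12-dien-1-yn-5-yloxy]prop-2-en-1-ylidene}chromium | C=C(C)C(=[Cr](=C=O)(=C=O)(=C=O)(=C=O)=C=O)O[C@@](C)(CCC#C)CC/C=C(\C)CCC=C(C)C | intermediate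
16 | tricarbonylchromium η6-arene complex of chromanol 17 (drawn as two components) | CC(C)=CCC/C(C)=C/CC[C@]1(C)CCc2cc(O)cc(C)c2O1.O=C=[Cr](=C=O)=C=O | intermediate (not isolated)
17 | (2R)-2-[(3E)-4,8-dimethylnona-3,7-dien-1-yl]-2,8-dimethylchroman-6-ol | CC(C)=CCC/C(C)=C/CC[C@]1(C)CCc2cc(O)cc(C)c2O1 | intermediate
18 | tert-butyl{[(2R)-2-[(3E)-4,8-dimethylnona-3,7-dien-1-yl]-2,8-dimethylchroman-6-yl]oxy}dimethylsilane | CC(C)=CCC/C(C)=C/CC[C@]1(C)CCc2cc(O[Si](C)(C)C(C)(C)C)cc(C)c2O1 | intermediate
19 | (2E,6E)-9-[(2R)-6-(tert-butyldimethylsilyloxy)-2,8-dimethylchroman-2-yl]-2,6-dimethylnona-2,6-dienal | O=C/C(C)=C/CC/C(C)=C/CC[C@]1(C)CCc2cc(O[Si](C)(C)C(C)(C)C)cc(C)c2O1 | intermediate (not isolated)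
20 | (2E,6E)-9-[(2R)-6-(tert-butyldimethylsilyloxy)-2,8-dimethylchroman-2-yl]-2,6-dimethylnona-2,6-dien-1-ol | OC/C(C)=C/CC/C(C)=C/CC[C@]1(C)CCc2cc(O[Si](C)(C)C(C)(C)C)cc(C)c2O1 | intermediate
21 | (2S,6E)-9-[(2R)-6-(tert-butyldimethylsilyloxy)-2,8-dimethylchroman-2-yl]-2,6-dimethylnon-6-en-1-ol | OC[C@@H](C)CCC/C(C)=C/CC[C@]1(C)CCc2cc(O[Si](C)(C)C(C)(C)C)cc(C)c2O1 | intermediate
22 | (2S,6E)-9-[(2R)-6-(tert-butyldimethylsilyloxy)-2,8-dimethylchroman-2-yl]-2,6-dimethylnon-6-enal | O=C[C@@H](C)CCC/C(C)=C/CC[C@]1(C)CCc2cc(O[Si](C)(C)C(C)(C)C)cc(C)c2O1 | intermediate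
23 | 1-chloro-3-methylbut-2-ene | CC(C)=CCCl | starting material
24 | (3-methylbut-2-en-1-yl)barium chloride | CC(C)=CC[Ba]Cl | intermediate (not isolated)
25 | (6S,10E)-13-[(2R)-6-(tert-butyldimethylsilyloxy)-2,8-dimethylchroman-2-yl]-2,6,10-trimethyltrideca-2,10-dien-5-ol (C5 epimers) | CC(C)=CCC(O)[C@@H](C)CCC/C(C)=C/CC[C@]1(C)CCc2cc(O[Si](C)(C)C(C)(C)C)cc(C)c2O1 | intermediate
26 | (6S,10E)-13-[(2R)-6-(tert-butyldimethylsilyloxy)-2,8-dimethylchroman-2-yl]-2,6,10-trimethyltrideca-2,10-dien-5-one | CC(C)=CCC(=O)[C@@H](C)CCC/C(C)=C/CC[C@]1(C)CCc2cc(O[Si](C)(C)C(C)(C)C)cc(C)c2O1 | intermediate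
27 | (6S,10E)-13-[(2R)-6-hydroxy-2,8-dimethylchroman-2-yl]-2,6,10-trimethyltrideca-2,10-dien-5-one | CC(C)=CCC(=O)[C@@H](C)CCC/C(C)=C/CC[C@]1(C)CCc2cc(O)cc(C)c2O1 | target

**Step count and risks**

Total steps: 15. Longest linear sequence: 14 (steps 1–5 and 7–15 from farnesol; step 6 is a side branch).

Step 7 (carries the label). The hindered tertiary alkoxide may add to the carbene carbon too slowly, so that the pivaloyloxycarbene decomposes first, or it may add in conjugate fashion to the isopropenyl group. The fallback uses known chemistry, sets out from alkynol 7 and returns at chromanol 17; it makes the arene intermolecularly and closes the pyran afterwards. Alkynol 7 is heated in THF at 50 °C with the known complex pentacarbonyl[(2E)-1-methoxybut-2-en-1-ylidene]chromium F1. The normal regiochemistry of a terminal alkyne places the chain ortho to the new hydroxyl and gives, after air, 2-[(3R,6E)-3-hydroxy-3,7,11-trimethyldodeca-6,10-dien-1-yl]-4-methoxy-6-methylphenol F2. Oxidation with (NH4)2Ce(NO3)6 in aqueous MeCN gives 2-[(3R,6E)-3-hydroxy-3,7,11-trimethyldodeca-6,10-dien-1-yl]-6-methyl-1,4-benzoquinone F3. HC(OMe)3, MeOH and pyridinium tosylate then close the tertiary hydroxyl onto the neighbouring carbonyl to give the cyclic ketal (2R)-8a-methoxy-2,8-dimethyl-2-[(3E)-4,8-dimethylnona-3,7-dien-1-yl]-3,4-dihydro-2H-chromen-6(8aH)-one F4. Zn in AcOH reduces F4 to 17; the C2–O bond is never broken, so configuration is retained.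

Step 8 (key step). Insertion may turn intermolecular and give oligomers, the tertiary C–O bond of the carbene may ionise on heating, or the vinylcarbene may be diverted before CO insertion. The fallback leaves chromium, sets out from silylated tosylate 5 and returns at chromanol 17. Copper-catalysed coupling (Li2CuCl4 cat., THF, −20 to 0 °C) of 5 with (2,5-dimethoxy-3-methylphenyl)magnesium bromide F5 gives triethyl{[(3R,6E)-1-(2,5-dimethoxy-3-methylphenyl)-3,7,11-trimethyldodeca-6,10-dien-3-yl]oxy}silane F6. Bu4NF gives (3R,6E)-1-(2,5-dimethoxy-3-methylphenyl)-3,7,11-trimethyldodeca-6,10-dien-3-ol F7. Oxidation with (NH4)2Ce(NO3)6 gives quinone F3, which is ketalised to F4 and reduced to 17 as described for step 7.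

Step 11. Enantioface discrimination may be poor, because a 2-methyl allylic alcohol differs in substitution pattern from geraniol, and the alkene may migrate before reduction. The fallback moves the stereo-determining reduction to the carboxylic acid oxidation level, where the carboxylate directs; it sets out from allylic alcohol 20 and returns at alcohol 21. MnO2 in CH2Cl2 gives enal 19. Pinnick oxidation (NaClO2, NaH2PO4, 2-methyl-2-butene, t-BuOH/H2O) gives (2E,6E)-9-[(2R)-6-(tert-butyldimethylsilyloxy)-2,8-dimethylchroman-2-yl]-2,6-dimethylnona-2,6-dienoic acid F8. Hydrogenation with Ru(OAc)2[(S)-H8-BINAP] in MeOH at low pressure, the established conditions for 2-methyl-2-alkenoic acids of the tiglic acid class, should give (2S,6E)-9-[(2R)-6-(tert-butyldimethylsilyloxy)-2,8-dimethylchroman-2-yl]-2,6-dimethylnon-6-enoic acid F9. LiAlH4 in THF at 0 °C then gives 21.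

**Further compounds**

F1 | step 7 | pentacarbonyl[(2E)-1-methoxybut-2-en-1-ylidene]chromium | C/C=C/C(OC)=[Cr](=C=O)(=C=O)(=C=O)(=C=O)=C=O
F2 | step 7 | 2-[(3R,6E)-3-hydroxy-3,7,11-trimethyldodeca-6,10-dien-1-yl]-4-methoxy-6-methylphenol | CC(C)=CCC/C(C)=C/CC[C@@](C)(O)CCc1cc(OC)cc(C)c1O
F3 | step 7 | 2-[(3R,6E)-3-hydroxy-3,7,11-trimethyldodeca-6,10-dien-1-yl]-6-methyl-1,4-benzoquinone | CC(C)=CCC/C(C)=C/CC[C@@](C)(O)CCC1=CC(=O)C=C(C)C1=O
F4 | step 7 | (2R)-8a-methoxy-2,8-dimethyl-2-[(3E)-4,8-dimethylnona-3,7-dien-1-yl]-3,4-dihydro-2H-chromen-6(8aH)-one (C8a epimers) | CC(C)=CCC/C(C)=C/CC[C@]1(C)CCC2=CC(=O)C=C(C)C2(OC)O1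
F5 | step 8 | (2,5-dimethoxy-3-methylphenyl)magnesium bromide | COc1cc(C)c(OC)c([Mg]Br)c1
F6 | step 8 | triethyl{[(3R,6E)-1-(2,5-dimethoxy-3-methylphenyl)-3,7,11-trimethyldodeca-6,10-dien-3-yl]oxy}silane | CC(C)=CCC/C(C)=C/CC[C@@](C)(O[Si](CC)(CC)CC)CCc1cc(OC)cc(C)c1OC
F7 | step 8 | (3R,6E)-1-(2,5-dimethoxy-3-methylphenyl)-3,7,11-trimethyldodeca-6,10-dien-3-ol | CC(C)=CCC/C(C)=C/CC[C@@](C)(O)CCc1cc(OC)cc(C)c1OC
F8 | step 11 | (2E,6E)-9-[(2R)-6-(tert-butyldimethylsilyloxy)-2,8-dimethylchroman-2-yl]-2,6-dimethylnona-2,6-dienoic acid | OC(=O)/C(C)=C/CC/C(C)=C/CC[C@]1(C)CCc2cc(O[Si](C)(C)C(C)(C)C)cc(C)c2O1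
F9 | step 11 | (2S,6E)-9-[(2R)-6-(tert-butyldimethylsilyloxy)-2,8-dimethylchroman-2-yl]-2,6-dimethylnon-6-enoic acid | OC(=O)[C@@H](C)CCC/C(C)=C/CC[C@]1(C)CCc2cc(O[Si](C)(C)C(C)(C)C)cc(C)c2O1
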